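## Structural features

The target is a hexaphenol built on a dibenzo-fused cycloheptanone: the ketone carbon Ca joins two resorcinol rings (outer ring A, central ring B), and the seven-membered ring is completed by two sp3 methines, Cb (on ring A, bearing 4-hydroxyphenyl) and Cc (on ring B). Cc is also the ring-fusion atom of an indane on ring B, whose other sp3 carbons are Ce (4-hydroxyphenyl, next to Cc) and Cd (3,5-dihydroxyphenyl, on ring B); ring B carries Cc at position 1, Ca at 2, hydroxyls at 3 and 5 and Cd at 6, and ring A carries Ca at position 1, hydroxyls at 3 and 5 and Cb at 6. The four stereocentres form one unbroken chain Cb–Cc–Ce–Cd in which every neighbouring pair is trans (Cb S, Cc R, Ce S, Cd S). Sensitive elements are the six phenols (kept as methyl ethers to the end), the electron-rich benzylic methines, and above all Cb–H and Cc–H, which are acidified through rings A and B by the Ca ketone and can epimerise, whereas Cd–H and Ce–H lack that activation. The real difficulty is the seven-membered ring: it is flanked on every side by ortho substituents, and its two stereocentres must be set relative to a Cd/Ce pair that cannot be corrected later. The plan uses the fact that Cb and Cc are neighbours and that each can be a carbonyl carbon, Cb as a diaryl ketone on ring A position 6 and Cc as the carbonyl of a 2,3-diarylindan-1-one fused to ring B, so the Cb–Cc bond can be made by reductive carbonyl coupling. That coupling leaves a Cb=Cc alkene exactly where the last two stereocentres are needed, and the Ca ketone is then the handle for settling them under thermodynamic control.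

## Logic of the disconnections

**23 to 22.** The six aryl O–CH3 bonds are cut last. Methyl ethers survive every condition of the route (low-valent titanium, osmium, hydrogenation, strong base) and keep the benzylic C–H bonds acidic enough for the equilibration; the forward step needs one reagent that cleaves all six without touching the ketone or the stereocentres.

**22 to 20 to 19.** The Cb–H and Cc–H bonds are removed, replacing two stereocentres by the Cb=Cc alkene of 19. This turns a four-stereocentre problem into a two-stereocentre one. The forward steps must add hydrogen to a tetrasubstituted triaryl alkene without reducing the ketone, and then allow both new centres in 20 to find the trans arrangement of 22 by reversible deprotonation, while Ce stays fixed.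

**19 to 17.** The Ca=O bond is exchanged for Ca=CH2. A free Ca ketone would be a third partner in the reductive coupling, so it is carried as a 1,1-diarylethene. The forward step needs an oxidative cleavage that takes the exposed disubstituted alkene and leaves the shielded tetrasubstituted one.

**17 to 15.** The Cb=Cc bond is cut, opening the seven-membered ring to a diketone in which the two carbonyl carbons sit on neighbouring arms of the Ca hinge. This is the largest simplification of the route: a crowded carbocycle becomes two independently made aryl ketones. The forward step must favour intramolecular coupling over simple reduction or dimerisation.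

**15 to 9 and 14.** The bond between ring B position 2 and Ca is cut, dividing the molecule into a chiral bromoindanone and an achiral alkenyl boronate of similar size. Boron is placed on the ring A partner so that the hindered, valuable bromide 9 is used directly. The forward step is a cross-coupling at a di-ortho-substituted aryl carbon.

**14 to 12 and 13.** The bond between ring A position 1 and Ca is cut, so Ca and its methylene arrive as a two-carbon linchpin. The more obvious ring A partner, a methyl ketone ortho to the aroyl group that is later enolised to a vinyl halide or triflate, is avoided on purpose: such a 1,2-diacylbenzene closes by intramolecular aldol as soon as the acetyl group is enolised and condenses with hydrazine-type reagents across both carbonyls. The forward step must stop after one of the two boron groups has reacted.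

**12 to 10 and 11.** The bond between ring A position 6 and the Cb carbonyl carbon is cut as an arene acylation. The forward step depends on attack ortho to bromine and para to methoxy.

**9 to 8.** No bond is cut; the racemate is divided. Cd is created in an electrocyclisation for which no dependable catalytic asymmetric version exists on triaryl enones, and once set it cannot racemise, so the resolution is placed here, four steps into the cheapest branch.

**8 to 7.** The bond between ring B position 6 and Cd is cut. The indanone becomes an acyclic enone, and the forward ring closure is directed to the only free ortho position of ring B, which both methoxy groups activate; the bromine at position 2 must survive the acid.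

**7 to 5 and 6.** The Ce=Cd double bond is cut as a carbonyl condensation between an activated methylene and an aromatic aldehyde.

**5 to 4 to 1 and 2.** The oxidation level at Cc is adjusted and the Cc–CH2 bond is cut as a benzylic Grignard addition to an aldehyde that already carries the ring B bromine and both oxygens.

## Other disconnections considered

**Alternative 1:** The cut takes ring B itself apart, at the bond between its positions 1 and 2. In the forward sense a base-mediated aldol of the doubly activated methylene onto the cyclopentanone carbonyl, then dehydration and enolisation, would aromatise ring B onto a pre-formed trans-diarylcyclopentane and give the resorcinol indane A1 from the tetraketone A2.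
- In favour: A1 already carries the Ca carbonyl on ring B position 2, so the hindered aryl–Ca bond of the chosen plan (steps 7 and 8) is obtained without any cross-coupling; on this point the alternative is the better one. Aromatisation is a strong driving force, and the trans-diaryl cyclopentanone core of A2 is a motif that catalytic asymmetric conjugate addition could deliver, which would be better than the resolution of step 5.
- Against: A2 is a 1,3,5,7-tetracarbonyl compound that can fold in several ways (aldol from the inner methylene, Claisen-type acylation, pyranone formation), and it is laborious to assemble. A1 has Cc as a plain methylene and ring A without Cb, so the entire seven-membered ring and both of its stereocentres are still missing.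
- Comparison: structurally it solves ring B and Ca but not the hard part; mechanistically it is metal-free ionic chemistry of comparable reliability only if the folding is controlled; in step count it is clearly longer, because Cc must be oxidised and Cb introduced before any ring closure resembling step 9 could follow.

**Alternative 2:** The cut removes three bonds of ring A (positions 1–6, 2–3 and 4–5), so that ring A becomes three alkynes. In the forward sense Cp*RuCl(cod) would unite the ynone and alkynyl boronate termini of the diyne A4 with the ethynyl boronate A5 in a [2+2+2] cycloaddition, giving the bis(boronate) A3 and closing ring A and the seven-membered ring in one step.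
- In favour: it is the most convergent of all the options. Cb and Cc are already in place before the ring forms, so no late equilibration is needed, which in principle is better than steps 11 and 12. Only oxidation of the two C–B bonds and demethylation would follow, two steps against four, also better.
- Against: A4 must contain all four stereocentres, with Cb as a propargylic benzylic methine set by acyclic control and prone to alkyne–allene isomerisation. The tether makes the metallacycle build a seven-membered ring, which is slow enough for homo-trimerisation of A5 to compete. A5 must insert with its boron meta to the other boron. The ynone is a Michael acceptor throughout.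
- Comparison: structurally more elegant, mechanistically much less secure (three selectivities in one step against one in step 9), and the saving after the key step is outweighed by the longer route to A4.

Key step: step 9

Assumption (chemistry): the all-trans arrangement of Cb, Cc, Ce and Cd is taken to be the most stable diastereomer of the hexamethyl ether, so that equilibration through the Ca ketone converges on 22.

## Route

Step 1
Reactants: 1 4-methoxybenzyl chloride; 2 2-bromo-3,5-dimethoxybenzaldehyde
Product: 4 rac-1-(2-bromo-3,5-dimethoxyphenyl)-2-(4-methoxyphenyl)ethan-1-ol, via 4-methoxybenzylmagnesium chloride 3 (not isolated)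
Conditions: Mg, THF, 0 °C, slow addition of 1; then 2, −20 to 0 °C; aq. NH4Cl
Reagents that add atoms: none
Why: Grignard addition to an aldehyde; 3 is formed cold and dilute to limit Wurtz homocoupling and adds to the formyl group of 2 much faster than it could exchange with the hindered aryl bromide. The racemic carbinol centre is removed in step 2.

Step 2
Reactants: 4 rac-1-(2-bromo-3,5-dimethoxyphenyl)-2-(4-methoxyphenyl)ethan-1-ol
Product: 5 1-(2-bromo-3,5-dimethoxyphenyl)-2-(4-methoxyphenyl)ethan-1-one
Conditions: Dess–Martin periodinane, CH2Cl2, rt
Reagents that add atoms: none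
Why: Dess–Martin oxidation of a secondary benzylic alcohol to the deoxybenzoin under near-neutral conditions; the aryl bromide and methyl ethers are inert.

Step 3
Reactants: 5 1-(2-bromo-3,5-dimethoxyphenyl)-2-(4-methoxyphenyl)ethan-1-one; 6 3,5-dimethoxybenzaldehyde
Product: 7 (E)-1-(2-bromo-3,5-dimethoxyphenyl)-3-(3,5-dimethoxyphenyl)-2-(4-methoxyphenyl)prop-2-en-1-one
Conditions: piperidine (0.3 equiv), AcOH (0.3 equiv), toluene, reflux, Dean–Stark
Reagents that add atoms: none
Why: Knoevenagel-type aldol condensation; the methylene of 5 is activated by the ketone and by the 4-methoxyphenyl group, and removal of water drives formation of the trisubstituted enone. The alkene geometry is of no consequence, because the cation of step 4 equilibrates it.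

Step 4
Reactants: 7 (E)-1-(2-bromo-3,5-dimethoxyphenyl)-3-(3,5-dimethoxyphenyl)-2-(4-methoxyphenyl)prop-2-en-1-one
Product: 8 rac-trans-7-bromo-3-(3,5-dimethoxyphenyl)-4,6-dimethoxy-2-(4-methoxyphenyl)indan-1-one
Conditions: TFA, 1,2-dichloroethane, 70 °C; then Et3N, CH2Cl2, rt
Reagents that add atoms: none
Why: Nazarov cyclisation (conrotatory 4π closure of the hydroxypentadienyl cation onto ring B); position 6 of ring B is the only free ortho position and is ortho and para to the two methoxy groups, so the new bond forms there and creates Cd. Tautomerisation and amine-mediated equilibration at Ce (alpha to the ketone) give the more stable trans isomer; an acid of moderate strength is chosen to avoid ipso-protonation and loss of the activated bromine.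

Step 5
Reactants: 8 rac-trans-7-bromo-3-(3,5-dimethoxyphenyl)-4,6-dimethoxy-2-(4-methoxyphenyl)indan-1-one
Product: 9 (2S,3S)-7-bromo-3-(3,5-dimethoxyphenyl)-4,6-dimethoxy-2-(4-methoxyphenyl)indan-1-one
Conditions: preparative SFC, amylose tris(3,5-dimethylphenylcarbamate) stationary phase, CO2/MeOH
Reagents that add atoms: none
Why: Resolution by chromatography on a chiral stationary phase; Cd is not acidic and Ce can only return to trans, so the separated enantiomer is configurationally secure. The bromine atom allows the absolute configuration to be assigned by anomalous-dispersion X-ray diffraction.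

Step 6
Reactants: 10 1-bromo-3,5-dimethoxybenzene; 11 4-methoxybenzoyl chloride
Product: 12 (2-bromo-4,6-dimethoxyphenyl)(4-methoxyphenyl)methanone
Conditions: SnCl4 (1.2 equiv), CH2Cl2, 0 °C to rt
Reagents that add atoms: none
Why: Friedel–Crafts acylation; the position ortho to bromine and para/ortho to the methoxy groups of 10 is the one electrophiles attack (as in its Vilsmeier formylation), and SnCl4 is mild enough to leave the methoxy group ortho to the new ketone intact. The symmetrical regioisomer, if formed, would be separable.

Step 7
Reactants: 12 (2-bromo-4,6-dimethoxyphenyl)(4-methoxyphenyl)methanone; 13 2,2'-(ethene-1,1-diyl)bis(4,4,5,5-tetramethyl-1,3,2-dioxaborolane)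
Product: 14 {2,4-dimethoxy-6-[1-(4,4,5,5-tetramethyl-1,3,2-dioxaborolan-2-yl)ethenyl]phenyl}(4-methoxyphenyl)methanone
Conditions: 13 (2.5 equiv), Pd[P(t-Bu)3]2 (5 mol %), aq. K3PO4, THF, 40 °C
Reagents that add atoms: none
Why: Suzuki–Miyaura mono-coupling of a geminal alkenyl bis(boronate); after the first arylation the remaining boronate is alpha-aryl and more hindered, and the excess of 13 suppresses a second arylation. Bringing Ca in as this two-carbon unit means an enolisable acetyl group never sits ortho to the aroyl ketone.

Step 8
Reactants: 9 (2S,3S)-7-bromo-3-(3,5-dimethoxyphenyl)-4,6-dimethoxy-2-(4-methoxyphenyl)indan-1-one; 14 {2,4-dimethoxy-6-[1-(4,4,5,5-tetramethyl-1,3,2-dioxaborolan-2-yl)ethenyl]phenyl}(4-methoxyphenyl)methanone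
Product: 15 (2S,3S)-3-(3,5-dimethoxyphenyl)-7-{1-[3,5-dimethoxy-2-(4-methoxybenzoyl)phenyl]ethenyl}-4,6-dimethoxy-2-(4-methoxyphenyl)indan-1-one
Conditions: 14 (1.5 equiv), Pd(OAc)2 (5 mol %), SPhos (10 mol %), K3PO4, toluene/H2O, 80 °C
Reagents that add atoms: none
Why: Suzuki–Miyaura coupling of a di-ortho-substituted aryl bromide with a 1,1-disubstituted alkenyl boronate; the bulky, electron-rich SPhos ligand supports oxidative addition of zerovalent palladium and reductive elimination at the crowded carbon, and the mild base keeps ketone alpha-arylation in check. Ce may enolise but returns to trans, and Cd is untouched.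

Step 9
Reactants: 15 (2S,3S)-3-(3,5-dimethoxyphenyl)-7-{1-[3,5-dimethoxy-2-(4-methoxybenzoyl)phenyl]ethenyl}-4,6-dimethoxy-2-(4-methoxyphenyl)indan-1-one
Product: 17 hexa-O-methyl tetracyclic diene with the seven-membered ring closed by a Cb=Cc double bond and an exocyclic methylene on Ca (Cd S, Ce S), via titanium pinacolate 16 (not isolated)
Conditions: TiCl4 (10 equiv), Zn (20 equiv), pyridine (5 equiv), THF, reflux; 15 added by syringe pump over 12 h (final about 2 mM)
Reagents that add atoms: none
Why: TiCl4 is reduced by Zn to low-valent (divalent) titanium, which transfers single electrons to both carbonyl groups; the diaryl ketone at Cb, the easier one to reduce, gives a ketyl that adds to the Cc indanone carbonyl to form the titanium pinacolate 16. At reflux 16 is deoxygenated on titanium, both C–O bonds breaking to leave the Cb=Cc alkene and titanium oxide. The closest known reaction type is the intramolecular McMurry coupling of diketones to cycloalkenes, in particular mixed diaryl ketone/alkyl aryl ketone couplings that give tetrasubstituted triarylethenes. The seven-membered ring (Cb, two ring A carbons, Ca, two ring B carbons, Cc) closes by carbon–carbon bond formation between two carbonyl carbons, a 7-exo-trig closure in which five of the seven atoms are sp2 and already held close by the two arenes and the Ca alkene hinge, so the entropic cost is small. No stereocentre is created: Cd is a spectator, and Ce, which could enolise on titanium while Cc is still a ketone, returns to trans and is locked once Cc becomes an alkene carbon. Chemoselectivity among three potential carbonyl carbons is secured by carrying Ca as a 1,1-diarylethene, which low-valent titanium does not reduce, and pyridine tempers the Lewis acidity that could otherwise protonate this alkene or cleave methyl ethers. Ring closure over intermolecular coupling is secured by slow addition at high dilution.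

Step 10
Reactants: 17 hexa-O-methyl tetracyclic diene with Cb=Cc and exocyclic Ca methylene
Product: 19 hexa-O-methyl enone: Ca ketone with the Cb=Cc double bond retained (Cd S, Ce S), via vicinal diol 18 (not isolated)
Conditions: OsO4 (5 mol %), NaIO4 (4 equiv), 2,6-lutidine (2 equiv), dioxane/H2O 3:1, rt
Reagents that add atoms: osmium tetroxide, O=[Os](=O)(=O)=O (transfers the oxygen that becomes the ketone oxygen); sodium periodate, [Na+].[O-]I(=O)(=O)=O (re-oxidises osmium and cleaves the diol)
Why: Lemieux–Johnson oxidation; OsO4 dihydroxylates the exposed 1,1-disubstituted exocyclic alkene far faster than the tetrasubstituted, triaryl-shielded Cb=Cc bond, and NaIO4 cleaves diol 18 to the diaryl ketone and formaldehyde. 2,6-Lutidine suppresses over-oxidation.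

Step 11
Reactants: 19 hexa-O-methyl enone with Ca ketone and Cb=Cc
Product: 20 hexa-O-methyl dihydro ketone with cis hydrogens at Cb and Cc, expected mainly as the Cc epimer of 22 (Cb S, Cc S, Cd S, Ce S)
Conditions: H2 (20–50 bar), Pd/C (10 wt %), EtOAc, 40 °C
Reagents that add atoms: none
Why: Heterogeneous hydrogenation of a tetrasubstituted stilbene-type alkene with syn delivery of both hydrogens; addition from the face remote from the neighbouring Ce aryl group should give Cb as required and Cc inverted, but any Cb/Cc mixture is acceptable because both centres are equilibrated in step 12. A neutral solvent and moderate pressure are chosen to spare the hindered diaryl ketone.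

Step 12
Reactants: 20 hexa-O-methyl dihydro ketone (Cc epimer of 22, or a Cb/Cc mixture)
Product: 22 all-trans hexa-O-methyl ether of the target (Cb S, Cc R, Cd S, Ce S), via potassium dienolate 21 (not isolated)
Conditions: KOt-Bu (0.3 equiv), t-BuOH/DMSO 1:4, 40 °C, degassed, argon; AcOH quench
Reagents that add atoms: none
Why: Base-mediated epimerisation through the vinylogous (ortho-quinodimethane) enolate; the Ca ketone acidifies Cc–H and Cb–H through rings B and A, so reversible deprotonation, of the kind used to racemise 4-aryl-1-tetralones, lets both centres settle trans to their neighbours. Ce–H has no such activation, stays fixed and anchors the absolute configuration; sub-stoichiometric base under dry, oxygen-free conditions limits autoxidation and Haller–Bauer cleavage.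

Step 13
Reactants: 22 all-trans hexa-O-methyl ether of the target
Product: 23 CNP0116600.1, the all-trans hexaphenol (Cb S, Cc R, Cd S, Ce S)
Conditions: BBr3 (15 equiv), CH2Cl2, −78 °C to rt; MeOH, then H2O
Reagents that add atoms: none
Why: Lewis-acid cleavage of all six aryl methyl ethers (the one ortho to the ketone first, through chelation); no later step exposes the free phenols to base, so the equilibrated stereocentres are kept.

## Compound list

1 | 4-methoxybenzyl chloride | COc1ccc(CCl)cc1 | starting material
2 | 2-bromo-3,5-dimethoxybenzaldehyde | COc1cc(C=O)c(Br)c(OC)c1 | starting material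
3 | 4-methoxybenzylmagnesium chloride (not isolated) | COc1ccc(C[Mg]Cl)cc1 | intermediate
4 | rac-1-(2-bromo-3,5-dimethoxyphenyl)-2-(4-methoxyphenyl)ethan-1-ol (racemic carbinol, centre removed in step 2) | COc1ccc(CC(O)c2cc(OC)cc(OC)c2Br)cc1 | intermediate
5 | 1-(2-bromo-3,5-dimethoxyphenyl)-2-(4-methoxyphenyl)ethan-1-one | COc1ccc(CC(=O)c2cc(OC)cc(OC)c2Br)cc1 | intermediate
6 | 3,5-dimethoxybenzaldehyde | COc1cc(C=O)cc(OC)c1 | starting material
7 | (E)-1-(2-bromo-3,5-dimethoxyphenyl)-3-(3,5-dimethoxyphenyl)-2-(4-methoxyphenyl)prop-2-en-1-one | COc1ccc(cc1)/C(=C\c1cc(OC)cc(OC)c1)C(=O)c1cc(OC)cc(OC)c1Br | intermediate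
8 | rac-trans-7-bromo-3-(3,5-dimethoxyphenyl)-4,6-dimethoxy-2-(4-methoxyphenyl)indan-1-one (racemate, written as both enantiomers) | Brc1c(OC)cc(OC)c2c1C(=O)[C@H](c1ccc(OC)cc1)[C@H]2c1cc(OC)cc(OC)c1.Brc1c(OC)cc(OC)c2c1C(=O)[C@@H](c1ccc(OC)cc1)[C@@H]2c1cc(OC)cc(OC)c1 | intermediate
9 | (2S,3S)-7-bromo-3-(3,5-dimethoxyphenyl)-4,6-dimethoxy-2-(4-methoxyphenyl)indan-1-one | Brc1c(OC)cc(OC)c2c1C(=O)[C@H](c1ccc(OC)cc1)[C@H]2c1cc(OC)cc(OC)c1 | intermediate
10 | 1-bromo-3,5-dimethoxybenzene | COc1cc(Br)cc(OC)c1 | starting material
11 | 4-methoxybenzoyl chloride | COc1ccc(C(=O)Cl)cc1 | starting material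
12 | (2-bromo-4,6-dimethoxyphenyl)(4-methoxyphenyl)methanone | COc1ccc(cc1)C(=O)c1c(Br)cc(OC)cc1OC | intermediate
13 | 2,2'-(ethene-1,1-diyl)bis(4,4,5,5-tetramethyl-1,3,2-dioxaborolane) | C=C(B1OC(C)(C)C(C)(C)O1)B1OC(C)(C)C(C)(C)O1 | starting material
14 | {2,4-dimethoxy-6-[1-(4,4,5,5-tetramethyl-1,3,2-dioxaborolan-2-yl)ethenyl]phenyl}(4-methoxyphenyl)methanone | C=C(B1OC(C)(C)C(C)(C)O1)c1cc(OC)cc(OC)c1C(=O)c1ccc(OC)cc1 | intermediate
15 | (2S,3S)-3-(3,5-dimethoxyphenyl)-7-{1-[3,5-dimethoxy-2-(4-methoxybenzoyl)phenyl]ethenyl}-4,6-dimethoxy-2-(4-methoxyphenyl)indan-1-one | C=C(c1cc(OC)cc(OC)c1C(=O)c1ccc(OC)cc1)c1c(OC)cc(OC)c2c1C(=O)[C@H](c1ccc(OC)cc1)[C@H]2c1cc(OC)cc(OC)c1 | intermediate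
16 | titanium pinacolate of 15 (not isolated; drawn as the bis(dichlorotitanium) diolate with trivalent titanium, carbinol configurations at Cb and Cc not defined) | C=C1c2cc(OC)cc(OC)c2C(O[Ti](Cl)Cl)(c2ccc(OC)cc2)C2(O[Ti](Cl)Cl)c3c1c(OC)cc(OC)c3[C@H](c1cc(OC)cc(OC)c1)[C@H]2c1ccc(OC)cc1 | intermediate
17 | hexa-O-methyl tetracyclic diene: Cb=Cc cycloheptene with exocyclic methylene on Ca (Cd S, Ce S) | C=C1c2cc(OC)cc(OC)c2C(c2ccc(OC)cc2)=C2c3c1c(OC)cc(OC)c3[C@H](c1cc(OC)cc(OC)c1)[C@H]2c1ccc(OC)cc1 | intermediate
18 | vicinal diol from dihydroxylation of the Ca methylene of 17 (not isolated; Ca configuration not defined) | OCC1(O)c2cc(OC)cc(OC)c2C(c2ccc(OC)cc2)=C2c3c1c(OC)cc(OC)c3[C@H](c1cc(OC)cc(OC)c1)[C@H]2c1ccc(OC)cc1 | intermediate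
19 | hexa-O-methyl enone: Ca ketone with Cb=Cc retained (Cd S, Ce S) | O=C1c2cc(OC)cc(OC)c2C(c2ccc(OC)cc2)=C2c3c1c(OC)cc(OC)c3[C@H](c1cc(OC)cc(OC)c1)[C@H]2c1ccc(OC)cc1 | intermediate
20 | hexa-O-methyl dihydro ketone, cis hydrogens at Cb and Cc, Cc epimer of 22 (Cb S, Cc S, Cd S, Ce S) | O=C1c2cc(OC)cc(OC)c2[C@H](c2ccc(OC)cc2)[C@H]2c3c1c(OC)cc(OC)c3[C@H](c1cc(OC)cc(OC)c1)[C@H]2c1ccc(OC)cc1 | intermediate
21 | potassium dienolate formed by deprotonation at Cc (not isolated; written in its carbanion resonance form) | [K+].O=C1c2cc(OC)cc(OC)c2[C@H](c2ccc(OC)cc2)[C-]2c3c1c(OC)cc(OC)c3[C@H](c1cc(OC)cc(OC)c1)[C@H]2c1ccc(OC)cc1 | intermediate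
22 | all-trans hexa-O-methyl ether of the target (Cb S, Cc R, Cd S, Ce S) | O=C1c2cc(OC)cc(OC)c2[C@H](c2ccc(OC)cc2)[C@@H]2c3c1c(OC)cc(OC)c3[C@H](c1cc(OC)cc(OC)c1)[C@H]2c1ccc(OC)cc1 | intermediate
23 | CNP0116600.1, all-trans hexaphenol (Cb S, Cc R, Cd S, Ce S) | O=C1c2cc(O)cc(O)c2[C@H](c2ccc(O)cc2)[C@@H]2c3c1c(O)cc(O)c3[C@H](c1cc(O)cc(O)c1)[C@H]2c1ccc(O)cc1 | target

## Step count and least certain steps

Total step count: 13. Longest linear sequence: 11 steps (steps 1–5 and 8–13, from 1 and 2); the ring A branch (steps 6 and 7) joins at step 8.

**Step 9 (key step).** The coupling may stop at the pinacol stage or divert into simple reduction of the diaryl ketone. The alkene to be formed is tetrasubstituted and flanked by ortho-methoxy and aryl groups, and deoxygenation needs both C–O bonds to align on titanium; residual Lewis acidity could also oligomerise the 1,1-diarylethene. Fallback: setting out from 15, the two ketones would be joined with SmI2 (THF/HMPA, −78 °C to rt) to give the cis-pinacol F1. Thiocarbonyldiimidazole (toluene, 110 °C) would convert it into the cyclic thionocarbonate F2, and Corey–Winter fragmentation with 1,3-dimethyl-2-phenyl-1,3,2-diazaphospholidine (40 °C) would return to the route at 17.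

**Step 12.** Inversion at Cc may be incomplete, because Cc–H is a tertiary, singly benzylic C–H and the less acidic of the two, and forcing base invites autoxidation of the carbanions or cleavage of the non-enolisable ketone; the equilibrium could also be less one-sided than assumed. Fallback: setting out from 19, Luche reduction (NaBH4, CeCl3·7H2O) would give the Ca carbinol, of which the epimer with hydroxyl on the face of the Ce aryl group, the carbinol F3, is used (the other is returned to 19 by oxidation). Hydroxyl-directed hydrogenation with [Ir(cod)(PCy3)(py)]PF6 should place both new hydrogens on that face, giving the dihydro carbinol F4. Dess–Martin oxidation then gives the Cb-epimeric ketone F5, in which Cc is already correct, and brief treatment with KOt-Bu in THF at 0 °C inverts only the more acidic Cb–H, coming back to the route at 22.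

**Step 11.** Hydrogen uptake may fail at the shielded tetrasubstituted alkene, or hydrogenolysis of the Ca carbonyl may set in under the forcing conditions needed to reduce it. Fallback: setting out from 19, dissolving-metal reduction (Li, NH3/THF, t-BuOH, −78 °C) would reduce the stilbene unit and the ketone by electron transfer to give the dihydro carbinol F6 as a diastereomer mixture. Dess–Martin oxidation then returns to the route at 20, as a Cb/Cc mixture that step 12 is designed to accept.

**Step 8.** Protodeboronation of 14 may outpace transmetalation at the crowded palladium centre, or oxidative addition into the di-ortho-substituted, electron-rich bromide may stall. Fallback with reversed polarity: setting out from 9, Miyaura borylation (B2pin2, Pd(OAc)2/SPhos, KOAc, dioxane) would give the aryl boronate F7, while 14 would be converted by bromodeboronation (CuBr2, MeOH/H2O) into the 1-bromovinyl ketone F8. Their coupling (Pd(OAc)2/SPhos, K3PO4) returns to the route at 15.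

**Step 7.** A second arylation of 13, or protodeboronation of the product, may erode the mono-coupling, since the parent alkenyl bis(boronate) is less hindered than its substituted relatives. Fallback: setting out from 12, Miyaura borylation would give the aryl boronate F9, and selective mono-coupling with excess 1,1-dichloroethene (Pd(PPh3)4, aq. K2CO3, THF) would give the 1-chlorovinyl ketone F10. Coupling of F10 with F7 (Pd(OAc)2/SPhos, K3PO4, 100 °C) returns to the route at 15 without passing through 14.

## Further compounds

F1 | step 9 | cis-pinacol (Cb,Cc-diol) of 15, carbinol configurations not defined | C=C1c2cc(OC)cc(OC)c2C(O)(c2ccc(OC)cc2)C2(O)c3c1c(OC)cc(OC)c3[C@H](c1cc(OC)cc(OC)c1)[C@H]2c1ccc(OC)cc1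
F2 | step 9 | cyclic thionocarbonate of F1 | C=C1c2cc(OC)cc(OC)c2C2(c3ccc(OC)cc3)OC(=S)OC23c2c1c(OC)cc(OC)c2[C@H](c1cc(OC)cc(OC)c1)[C@H]3c1ccc(OC)cc1
F3 | step 12 | Ca carbinol of 19 with hydroxyl on the face of the Ce aryl group | O[C@@H]1c2cc(OC)cc(OC)c2C(c2ccc(OC)cc2)=C2c3c1c(OC)cc(OC)c3[C@H](c1cc(OC)cc(OC)c1)[C@H]2c1ccc(OC)cc1
F4 | step 12 | dihydro carbinol with Ca–OH, Cb–H and Cc–H on the same face | O[C@@H]1c2cc(OC)cc(OC)c2[C@@H](c2ccc(OC)cc2)[C@@H]2c3c1c(OC)cc(OC)c3[C@H](c1cc(OC)cc(OC)c1)[C@H]2c1ccc(OC)cc1
F5 | step 12 | Cb epimer of 22 (Cb R, Cc R, Cd S, Ce S) | O=C1c2cc(OC)cc(OC)c2[C@@H](c2ccc(OC)cc2)[C@@H]2c3c1c(OC)cc(OC)c3[C@H](c1cc(OC)cc(OC)c1)[C@H]2c1ccc(OC)cc1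
F6 | step 11 | dihydro Ca carbinol from dissolving-metal reduction (mixture at Ca, Cb and Cc) | OC1c2cc(OC)cc(OC)c2C(c2ccc(OC)cc2)C2c3c1c(OC)cc(OC)c3[C@H](c1cc(OC)cc(OC)c1)[C@H]2c1ccc(OC)cc1
F7 | step 8 | (2S,3S)-3-(3,5-dimethoxyphenyl)-4,6-dimethoxy-2-(4-methoxyphenyl)-7-(4,4,5,5-tetramethyl-1,3,2-dioxaborolan-2-yl)indan-1-one | CC1(C)OB(OC1(C)C)c1c(OC)cc(OC)c2c1C(=O)[C@H](c1ccc(OC)cc1)[C@H]2c1cc(OC)cc(OC)c1
F8 | step 8 | [2-(1-bromoethenyl)-4,6-dimethoxyphenyl](4-methoxyphenyl)methanone | C=C(Br)c1cc(OC)cc(OC)c1C(=O)c1ccc(OC)cc1
F9 | step 7 | [2,4-dimethoxy-6-(4,4,5,5-tetramethyl-1,3,2-dioxaborolan-2-yl)phenyl](4-methoxyphenyl)methanone | COc1ccc(cc1)C(=O)c1c(B2OC(C)(C)C(C)(C)O2)cc(OC)cc1OC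
F10 | step 7 | [2-(1-chloroethenyl)-4,6-dimethoxyphenyl](4-methoxyphenyl)methanone | C=C(Cl)c1cc(OC)cc(OC)c1C(=O)c1ccc(OC)cc1
A1 | alternative 1 | ring B resorcinol indane carrying the 3,5-dimethoxybenzoyl group on ring B position 2 | O=C(c1cc(OC)cc(OC)c1)c1c(O)cc(O)c2c1C[C@H](c1ccc(OC)cc1)[C@H]2c1cc(OC)cc(OC)c1
A2 | alternative 1 | trans-3-(3,5-dimethoxyphenyl)-4-(4-methoxyphenyl)cyclopentanone bearing at C2 a 5-(3,5-dimethoxyphenyl)-1,3,5-trioxopentyl chain (C2 not defined, it enolises) | O=C1C[C@H](c2ccc(OC)cc2)[C@@H](c2cc(OC)cc(OC)c2)C1C(=O)CC(=O)CC(=O)c1cc(OC)cc(OC)c1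
A3 | alternative 2 | hexa-O-methyl skeleton with ring A as 3,5-bis(pinacol boronate) | O=C1c2cc(B3OC(C)(C)C(C)(C)O3)cc(B3OC(C)(C)C(C)(C)O3)c2[C@H](c2ccc(OC)cc2)[C@@H]2c3c1c(OC)cc(OC)c3[C@H](c1cc(OC)cc(OC)c1)[C@H]2c1ccc(OC)cc1
A4 | alternative 2 | indane diyne: propynoyl group on ring B position 2 and a 1-(4-methoxyphenyl)-3-(pinacolboryl)prop-2-ynyl group on Cc | C#CC(=O)c1c(OC)cc(OC)c2c1[C@@H]([C@@H](c1ccc(OC)cc1)C#CB1OC(C)(C)C(C)(C)O1)[C@H](c1ccc(OC)cc1)[C@H]2c1cc(OC)cc(OC)c1
A5 | alternative 2 | 2-ethynyl-4,4,5,5-tetramethyl-1,3,2-dioxaborolane | C#CB1OC(C)(C)C(C)(C)O1
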